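**Plan**

- Feature (spiro[4.5]decane numbering: C1–C4 cyclopentane with isopropenyl at C2 and O at C4, C5 spiro, C6–C10 six-membered ring): the spiro carbon C5 is para to the C8 carbonyl and flanked by the two methyl-bearing carbons C6 and C10. The enone ring is therefore a dearomatised 4-substituted 3,5-dimethylphenol, and C4 is a former aryl aldehyde carbon.
- Retrosynthesis: remove the two esters, return C4 to a ketone masked as a 1,3-dithiane and the six-membered ring to the symmetric 2,5-dienone, then cut C3–C4 and C1–C5.
- Forward: the dithiane carbanion (umpolung of the aldehyde carbon) and the phenoxide para carbon of one arene act as a 1,2-dinucleophile toward an enantiopure C6 1,3-bis-electrophile. One pot closes the cyclopentane, dearomatises the arene and delivers the whole C15 skeleton.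
- The dithiane is umpolung group, temporary ring and steric shield; it is removed in step 10.
- Stereochemistry: C2 from lipase desymmetrisation of a prochiral diol; C5 and C10 from CuH conjugate reduction of one dienone arm (dithiane blocks the C4 face, isopropenyl and ligand choose the arm); C4 from hydride attack anti to the C10 methyl; C9 from enolate hydroxylation anti to that methyl.

Key step: step 8

Assumption: the lipase acetylates the hydroxymethyl arm that gives (R)-5; if its preference is the opposite, the same enzyme is used to hydrolyse the diacetate of 4, which gives (R)-5 as well.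

**Route**

Step 1
Reactants: 1 diethyl 2-(propan-2-ylidene)malonate
Product: 3 diethyl 2-(prop-1-en-2-yl)malonate, via lithium dienolate 2 (not isolated)
Conditions: LDA (1.1 equiv), THF, −78 °C; then AcOH, −78 °C
Reagents that add atoms: none
Why: Kinetic deconjugation of an alkylidene malonate: LDA removes a γ-methyl proton and α-protonation of the dienolate should leave the β,γ-unsaturated (isopropenyl) malonate; no stereocentre.

Step 2
Reactants: 3 diethyl 2-(prop-1-en-2-yl)malonate
Product: 4 2-(prop-1-en-2-yl)propane-1,3-diol
Conditions: LiAlH4, Et2O, 0 °C to rt; Fieser work-up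
Reagents that add atoms: none
Why: Hydride reduction of a 2-substituted malonate to the prochiral 2-substituted propane-1,3-diol; the isolated 1,1-disubstituted alkene is inert.

Step 3
Reactants: 4 2-(prop-1-en-2-yl)propane-1,3-diol
Product: 5 (R)-3-hydroxy-2-(prop-1-en-2-yl)propyl acetate
Conditions: lipase PS (immobilised), vinyl acetate, i-Pr2O, rt
Reagents that add atoms: vinyl acetate, C=COC(C)=O
Why: Lipase-catalysed desymmetrisation by irreversible transesterification; the enzyme acylates one of the two enantiotopic CH2OH arms, which makes the central carbon (later C2) stereogenic.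

Step 4
Reactants: 5 (R)-3-hydroxy-2-(prop-1-en-2-yl)propyl acetate
Product: 6 (S)-3-bromo-2-(prop-1-en-2-yl)propyl acetate
Conditions: CBr4, PPh3, CH2Cl2, 0 °C
Reagents that add atoms: carbon tetrabromide, BrC(Br)(Br)Br
Why: Appel bromination of the primary alcohol under neutral conditions that spare the acetate and the alkene; the stereocentre is not a reacting carbon (the descriptor changes only by priority).

Step 5
Reactants: 6 (S)-3-bromo-2-(prop-1-en-2-yl)propyl acetate
Product: 7 (S)-3-bromo-2-(prop-1-en-2-yl)propan-1-ol
Conditions: K2CO3 (cat.), MeOH, 0 °C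
Reagents that add atoms: none
Why: Base-catalysed transesterification (methanolysis) of the acetate; low temperature should prevent oxetane closure or bromide displacement.

Step 6
Reactants: 7 (S)-3-bromo-2-(prop-1-en-2-yl)propan-1-ol
Product: 8 (S)-3-bromo-2-(prop-1-en-2-yl)propyl trifluoromethanesulfonate
Conditions: Tf2O, 2,6-lutidine, CH2Cl2, −78 °C; cold filtration, used at once
Reagents that add atoms: trifluoromethanesulfonic anhydride, O=S(=O)(OS(=O)(=O)C(F)(F)F)C(F)(F)F
Why: O-Triflation with a hindered base gives a 1,3-bis-electrophile with two leaving groups of very different reactivity (triflate far above bromide), which later fixes the order of the two substitutions.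

Step 7
Reactants: 9 4-hydroxy-2,6-dimethylbenzaldehyde
Product: 10 4-(1,3-dithian-2-yl)-3,5-dimethylphenol
Conditions: propane-1,3-dithiol, BF3·OEt2, CH2Cl2, 0 °C to rt
Reagents that add atoms: propane-1,3-dithiol, SCCCS
Why: Lewis-acid thioacetalisation of the aldehyde (Corey–Seebach dithiane), tolerated by the free phenol; it turns the aldehyde carbon into a latent nucleophile.

Step 8
Reactants: 10 4-(1,3-dithian-2-yl)-3,5-dimethylphenol; 8 (S)-3-bromo-2-(prop-1-en-2-yl)propyl trifluoromethanesulfonate
Product: 13 (2R)-6,10-dimethyl-2-(prop-1-en-2-yl)spiro[4.5]deca-6,9-diene-4,8-dione 4-(propane-1,3-diyl dithioketal), via dilithium dianion 11 (not isolated), via lithium phenoxide bromide 12 (not isolated)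
Conditions: n-BuLi (2.1 equiv), THF–DMPU, −78 to −20 °C; 8 (1.05 equiv), −78 °C; then dilution, 50 °C
Reagents that add atoms: none
Why: Proposed new method: n-BuLi removes the phenolic proton and then the dithiane C2–H to give dianion 11, whose soft carbanion displaces the primary triflate of 8 at −78 °C (Corey–Seebach alkylation, the umpolung bond C3–C4) while the lithium phenoxide and the bromide stay untouched; on warming, phenoxide 12 attacks the CH2Br carbon through its para carbon and closes the cyclopentane by a 5-exo-tet alkylation that dearomatises the ring to the cross-conjugated dienone (bond C1–C5). The closest known reaction types are the alkylation of 2-lithio-2-aryl-1,3-dithianes with primary triflates and the Ar1-5 spirocyclisation of 4-(ω-haloalkyl)phenoxides; their one-pot union on a phenoxide–dithianyl dianion is the new element. No stereocentre is made: C2 comes unchanged from 8 because none of its bonds takes part, and C5 is not yet stereogenic because the two dienone arms are identical. The step needs C- over O-alkylation and triflate-before-bromide order: the para relation of oxygen and tether rules out intramolecular O-alkylation and leaves the ipso carbon as the only ring position within reach, dilution suppresses intermolecular O-alkylation, and the leaving-group gap makes the triflate carbon C3 and the bromide carbon C1, which fixes the (2R) configuration.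

Step 9
Reactants: 13 (2R)-6,10-dimethyl-2-(prop-1-en-2-yl)spiro[4.5]deca-6,9-diene-4,8-dione 4-(propane-1,3-diyl dithioketal)
Product: 15 (2R,5S,10S)-6,10-dimethyl-2-(prop-1-en-2-yl)spiro[4.5]dec-6-ene-4,8-dione 4-(propane-1,3-diyl dithioketal), via silyl dienol ether 14 (not isolated)
Conditions: Cu(OAc)2 (5 mol %), (R)-DTBM-SEGPHOS (5 mol %), PhMe2SiH (1.5 equiv), toluene, 0 °C to rt, no proton source; then 1 M HCl, THF, 0 °C
Reagents that add atoms: none
Why: Copper hydride asymmetric 1,4-reduction (conjugate hydrosilylation of a β,β-disubstituted cyclohexenone) should stop after one arm because silyl dienol ether 14 is inert to further reduction; hydride should reach C10 from the C1 face since the dithiane on C4 blocks the other face of both arms, which places the C10 methyl cis to C4, and the arm should be chosen by the C2 isopropenyl group, which shields the arm on its own side, reinforced by the (R)-ligand, whose facial preference for 3-methylcyclohexenones is expected to address this arm on the open face (the mirror-image ligand would be taken if the pairing proved mismatched), giving (5S,10S).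

Step 10
Reactants: 15 (2R,5S,10S)-6,10-dimethyl-2-(prop-1-en-2-yl)spiro[4.5]dec-6-ene-4,8-dione 4-(propane-1,3-diyl dithioketal)
Product: 16 (2R,5S,10S)-6,10-dimethyl-2-(prop-1-en-2-yl)spiro[4.5]dec-6-ene-4,8-dione
Conditions: MeI (excess), CaCO3, MeCN–H2O (4:1), 45 °C
Reagents that add atoms: water, O
Why: Alkylative dithiane hydrolysis (S-methylation, ring opening to the thionium ion, capture by water) under buffered neutral conditions that should spare the enone, the isopropenyl group and the C10 centre; no new stereocentre.

Step 11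
Reactants: 16 (2R,5S,10S)-6,10-dimethyl-2-(prop-1-en-2-yl)spiro[4.5]dec-6-ene-4,8-dione
Product: 17 (2R,4S,5S,10S)-4-hydroxy-6,10-dimethyl-2-(prop-1-en-2-yl)spiro[4.5]dec-6-en-8-one
Conditions: NaBH4, MeOH–CH2Cl2 (1:1), −78 °C
Reagents that add atoms: none
Why: Borohydride reduction at low temperature should select the saturated cyclopentanone over the less electrophilic β,β-disubstituted enone, and hydride should approach C4 from the side of the sp2 carbon C6 because the C10 methyl, cis to C4, shields the other face, which gives the (4S) alcohol with OH cis to C10 and trans to the isopropenyl group.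

Step 12
Reactants: 17 (2R,4S,5S,10S)-4-hydroxy-6,10-dimethyl-2-(prop-1-en-2-yl)spiro[4.5]dec-6-en-8-one
Product: 18 (2R,4S,5S,10S)-6,10-dimethyl-8-oxo-2-(prop-1-en-2-yl)spiro[4.5]dec-6-en-4-yl 3-methylbut-2-enoate
Conditions: 3-methylbut-2-enoyl chloride, pyridine, DMAP (cat.), CH2Cl2, 0 °C to rt
Reagents that add atoms: 3-methylbut-2-enoyl chloride, CC(C)=CC(=O)Cl
Why: DMAP-catalysed acylation of the hindered secondary alcohol with retention at C4; pyridine as the only base and low temperature should limit deconjugation of the senecioyl group through its vinylketene.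

Step 13
Reactants: 18 (2R,4S,5S,10S)-6,10-dimethyl-8-oxo-2-(prop-1-en-2-yl)spiro[4.5]dec-6-en-4-yl 3-methylbut-2-enoate
Product: 20 (2R,4S,5S,9S,10R)-9-hydroxy-6,10-dimethyl-8-oxo-2-(prop-1-en-2-yl)spiro[4.5]dec-6-en-4-yl 3-methylbut-2-enoate, via potassium enolate 19 (not isolated)
Conditions: KHMDS (1.05 equiv), THF, −78 °C; 2-(phenylsulfonyl)-3-phenyloxaziridine, −78 °C; aq. NH4Cl
Reagents that add atoms: 2-(phenylsulfonyl)-3-phenyloxaziridine, O=S(=O)(c1ccccc1)N1OC1c1ccccc1
Why: Kinetic α′-deprotonation of the enone at C9 and enolate hydroxylation with an N-sulfonyloxaziridine; oxygen should arrive anti to the adjacent C10 methyl and to the ester-bearing C4, both on the other face, which gives the 9,10-trans (9S) ketol.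

Step 14
Reactants: 20 (2R,4S,5S,9S,10R)-9-hydroxy-6,10-dimethyl-8-oxo-2-(prop-1-en-2-yl)spiro[4.5]dec-6-en-4-yl 3-methylbut-2-enoate
Product: 21 (2R,4S,5S,9S,10R)-9-acetoxy-6,10-dimethyl-8-oxo-2-(prop-1-en-2-yl)spiro[4.5]dec-6-en-4-yl 3-methylbut-2-enoate
Conditions: Ac2O, pyridine, DMAP (cat.), CH2Cl2, rt
Reagents that add atoms: acetic anhydride, CC(=O)OC(C)=O
Why: DMAP-catalysed acetylation of the secondary α-ketol with retention at C9, which completes the target.

**Compound list**

1 | diethyl 2-(propan-2-ylidene)malonate | CCOC(=O)C(=C(C)C)C(=O)OCC | starting material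
2 | lithium dienolate of 1 | C=C(C)C(C(=O)OCC)=C([O-])OCC.[Li+] | intermediate
3 | diethyl 2-(prop-1-en-2-yl)malonate | C=C(C)C(C(=O)OCC)C(=O)OCC | intermediate
4 | 2-(prop-1-en-2-yl)propane-1,3-diol | C=C(C)C(CO)CO | intermediate
5 | (R)-3-hydroxy-2-(prop-1-en-2-yl)propyl acetate | C=C(C)[C@H](CO)COC(C)=O | intermediate
6 | (S)-3-bromo-2-(prop-1-en-2-yl)propyl acetate | C=C(C)[C@H](CBr)COC(C)=O | intermediate
7 | (S)-3-bromo-2-(prop-1-en-2-yl)propan-1-ol | C=C(C)[C@H](CBr)CO | intermediate
8 | (S)-3-bromo-2-(prop-1-en-2-yl)propyl trifluoromethanesulfonate | C=C(C)[C@H](CBr)COS(=O)(=O)C(F)(F)F | intermediate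
9 | 4-hydroxy-2,6-dimethylbenzaldehyde | Cc1cc(O)cc(C)c1C=O | starting material
10 | 4-(1,3-dithian-2-yl)-3,5-dimethylphenol | Cc1cc(O)cc(C)c1C1SCCCS1 | intermediate
11 | dilithium salt of 10 (phenoxide and 2-dithianyl carbanion) | Cc1cc([O-])cc(C)c1[C-]1SCCCS1.[Li+].[Li+] | intermediate
12 | lithium 4-{2-[(2R)-2-(bromomethyl)-3-methylbut-3-en-1-yl]-1,3-dithian-2-yl}-3,5-dimethylphenolate | C=C(C)[C@H](CBr)CC1(SCCCS1)c1c(C)cc([O-])cc1C.[Li+] | intermediate
13 | (2R)-6,10-dimethyl-2-(prop-1-en-2-yl)spiro[4.5]deca-6,9-diene-4,8-dione 4-(propane-1,3-diyl dithioketal) | C=C(C)[C@H]1CC2(SCCCS2)C3(C1)C(C)=CC(=O)C=C3C | intermediate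
14 | (2R,5S,10S)-8-[dimethyl(phenyl)silyloxy]-6,10-dimethyl-2-(prop-1-en-2-yl)spiro[4.5]deca-6,8-dien-4-one propane-1,3-diyl dithioketal | C=C(C)[C@H]1CC3(SCCCS3)[C@]2(C1)C(C)=CC(O[Si](C)(C)c4ccccc4)=C[C@@H]2C | intermediate
15 | (2R,5S,10S)-6,10-dimethyl-2-(prop-1-en-2-yl)spiro[4.5]dec-6-ene-4,8-dione 4-(propane-1,3-diyl dithioketal) | C=C(C)[C@H]1CC3(SCCCS3)[C@]2(C1)C(C)=CC(=O)C[C@@H]2C | intermediate
16 | (2R,5S,10S)-6,10-dimethyl-2-(prop-1-en-2-yl)spiro[4.5]dec-6-ene-4,8-dione | C=C(C)[C@H]1CC(=O)[C@]2(C1)C(C)=CC(=O)C[C@@H]2C | intermediate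
17 | (2R,4S,5S,10S)-4-hydroxy-6,10-dimethyl-2-(prop-1-en-2-yl)spiro[4.5]dec-6-en-8-one | C=C(C)[C@H]1C[C@H](O)[C@]2(C1)C(C)=CC(=O)C[C@@H]2C | intermediate
18 | (2R,4S,5S,10S)-6,10-dimethyl-8-oxo-2-(prop-1-en-2-yl)spiro[4.5]dec-6-en-4-yl 3-methylbut-2-enoate | C=C(C)[C@H]1C[C@H](OC(=O)C=C(C)C)[C@]2(C1)C(C)=CC(=O)C[C@@H]2C | intermediate
19 | potassium C8–C9 enolate of 18 | C=C(C)[C@H]1C[C@H](OC(=O)C=C(C)C)[C@]2(C1)C(C)=CC([O-])=C[C@@H]2C.[K+] | intermediate
20 | (2R,4S,5S,9S,10R)-9-hydroxy-6,10-dimethyl-8-oxo-2-(prop-1-en-2-yl)spiro[4.5]dec-6-en-4-yl 3-methylbut-2-enoate | C=C(C)[C@H]1C[C@H](OC(=O)C=C(C)C)[C@]2(C1)C(C)=CC(=O)[C@@H](O)[C@@H]2C | intermediate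
21 | (2R,4S,5S,9S,10R)-9-acetoxy-6,10-dimethyl-8-oxo-2-(prop-1-en-2-yl)spiro[4.5]dec-6-en-4-yl 3-methylbut-2-enoate | C=C(C)[C@H]1C[C@H](OC(=O)C=C(C)C)[C@]2(C1)C(C)=CC(=O)[C@@H](OC(C)=O)[C@@H]2C | target

**Count and risks**

Total steps: 14. Longest linear sequence: 13 steps (steps 1–6, then 8–14).

Step 8 (proposed new method). The two substitutions may fail to run in one pot: the hindered dithianyl carbanion may act as a base on the β-branched triflate (elimination through the allylic C–H), or intermolecular O-alkylation of the phenoxide may outrun para-C ring closure. The fallback separates the two known events. From 10, silylation (TBSCl, imidazole, DMF) gives tert-butyl[4-(1,3-dithian-2-yl)-3,5-dimethylphenoxy]dimethylsilane F1. Lithiation (n-BuLi, THF, −30 °C) and Corey–Seebach alkylation with 8 at −78 °C gives (R)-{4-[2-(2-(bromomethyl)-3-methylbut-3-en-1-yl)-1,3-dithian-2-yl]-3,5-dimethylphenoxy}(tert-butyl)dimethylsilane F2. Fluoride (TBAF, THF, 60 °C, high dilution) then frees the phenoxide, which closes the ring by the Ar1-5 alkylation, and the sequence returns to the route at 13.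

Step 9. Hydride may be delivered to the other arm, or from the C4 face through sulfur coordination of copper, and turnover at the neopentyl β-carbon may be slow. The fallback replaces steric control by the substrate with control by a protein pocket. From 13, a panel of ene-reductases of the Old Yellow Enzyme class (NADPH recycled with glucose and glucose dehydrogenase) is screened for the enzyme that reduces the required arm from the required face. This gives 15 directly, so no new compound is made (none F0).

Step 11. Hydride may enter from the C10-methyl side, which gives poor or reversed facial selectivity at C4. The fallback uses the epimer instead of discarding it. From 16, the reduction then gives (2R,4R,5S,10S)-4-hydroxy-6,10-dimethyl-2-(prop-1-en-2-yl)spiro[4.5]dec-6-en-8-one F3. Mitsunobu esterification with 3-methylbut-2-enoic acid (PPh3, DIAD, toluene) inverts C4 and installs the senecioate in the same operation, returning to the route at 18.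

Further compounds
F1 | step 8 | tert-butyl[4-(1,3-dithian-2-yl)-3,5-dimethylphenoxy]dimethylsilane | Cc1cc(O[Si](C)(C)C(C)(C)C)cc(C)c1C1SCCCS1
F2 | step 8 | (R)-{4-[2-(2-(bromomethyl)-3-methylbut-3-en-1-yl)-1,3-dithian-2-yl]-3,5-dimethylphenoxy}(tert-butyl)dimethylsilane | C=C(C)[C@H](CBr)CC1(SCCCS1)c1c(C)cc(O[Si](C)(C)C(C)(C)C)cc1C
F0 | step 9 | none | none
F3 | step 11 | (2R,4R,5S,10S)-4-hydroxy-6,10-dimethyl-2-(prop-1-en-2-yl)spiro[4.5]dec-6-en-8-one | C=C(C)[C@H]1C[C@@H](O)[C@]2(C1)C(C)=CC(=O)C[C@@H]2C
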